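## Structural features

For bookkeeping the carbons are numbered as follows: C1 is the ketone carbon, C2 its CH2, C3 the ether CH, C4 the CMe2 carbon, C5 the CH next to the spiro carbon, C6 the ether CH2, C7 the lactone carbonyl, C8 the lactone α-CH, C9 the ring-fusion CH, C10 the spiro carbon, C11 and C12 ring CH2 groups, C13 the CH that carries the acrylic acid, C14 a ring CH2, C15 the CO2H carbon, C16/C17 the C=CH2 unit and C20 the lactone OCH2. The molecule has three ring systems. A cyclohexane (C8, C9, C11–C14) is cis-fused across C8–C9 to a δ-lactone (C7, O, C20, C10). An 8,8-dimethyl-6-oxabicyclo[3.2.1]octan-3-one (carbocycle C1–C5 plus C10, bridged by O–C6) hangs on the same spiro carbon C10. There are six stereocentres: the quaternary C10 is flanked by C9 and C5, C8 is next to C9, C3 is a bridgehead that the bridge itself fixes, and C13 sits 1,4 to C9 with its substituent equatorial and trans to C10. Fragile points are the epimerisable C8–H, the 2-substituted acrylic acid (a Michael acceptor), and the β-acyloxy ketone C20–O/C1=O: once the lactone is opened, the β-hydroxy ketone with its quaternary α-carbon can lose formaldehyde by retro-aldol, so late hydrolytic base is to be avoided. The real difficulty is the quaternary C10 in the right relation to C9 and C5, made while the cyclohexane is closed and C8 ends up cis. The key step exploits that C1=O and C7=O are 1,5-related through C10–C9–C8. Reconnecting C1 to C8 gives a cyclobutane (C1, C8, C9, C10) whose C8–C9 and C1–C10 bonds come from a dioxinone C=C (C8=C1, with C7 as its carbonyl and C2 as its methyl) and a C9=C10 alkene.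

## Logic of the disconnections

37 to 36: the C15–C16 bond is cut. The acid is added last to a terminal alkyne, so no acrylate has to pass through the photochemical, basic or Lewis acidic steps and no ester has to be hydrolysed next to the lactone. The forward step must be Markovnikov-selective and must tolerate ketone and lactone.

36 to 34: the C2–C3 bond is cut. The carbocycle of the oxabicycle is closed by the enol silane of the C1 methyl ketone onto an oxocarbenium ion at C3; the bridge can only form cis, so C3 needs no control. The demand is selective ionisation of the acetal and enolisation of the ketone without touching C8.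

34 to 32: the lactone O–C7 bond and both silicon groups are removed. This leaves an open keto ester that is the direct fragmentation product. The forward step must lactonise faster than the freed β-hydroxy ketone undergoes retro-aldol, and C8 must be cis.

32 to 30: the C1–C8 bond is reconnected. Forward, base opens the dioxanone and the cyclobutanolate fragments, which unveils the C1 ketone and the C7 ester and erases the stereocentres at C1 and C8. The demand is protonation at C8 anti to C10.

30 to 29: the C8–C9 and C1–C10 bonds are cut; this is the key step. Two rings and both bonds to the future spiro and fusion carbons come from one intramolecular [2+2] photocycloaddition, and 29 keeps only C5 and C13 as stereocentres. The forward step needs fused regiochemistry, attack on one alkene face and retention of the E geometry. Three design points in 29 serve this.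
- C13 already has the target configuration, so no late epimerisation is planned.
- C13 carries a silyl alkyne instead of a dioxolane-masked acetyl group. Such a ketal would be at risk under the silyl triflate of step 17, and the unmasked ketone would compete with the C1 ketone in enol triflate formation.
- The irradiation is run without a triplet sensitiser, so that the alkene is not isomerised.

29 to 24 and 26: the C8–C14 bond is cut as an sp2–sp3 cross-coupling. The intact dioxinone is then introduced under neutral conditions; acid-mediated dioxinone formation from a β-keto ester would not spare the acetal and the silyl ether. 26 goes back to 25 by cutting C–I.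

24 to 21 (through 23 and 22): only functional groups change (iodide from mesylate, silyl ether, CH2OH from the ester). The demand is chemoselectivity between the two oxygenated carbons, which the mesylate carried from step 8 provides.

21 to 10 and 16 (through 19): the C9=C10 bond is cut as an aldol addition followed by elimination. This joins the two stereo-bearing halves and the planar ester decides the alkene geometry. The demand is E selectivity with a branched α-substituent.

16 to 11 and 12 (through 15): the C9–C11 bond (hydroformylation adds C9 as the aldehyde) and the C13–C16 bond (alkynyl opening of a vinyl epoxide) are cut. C13 then comes from a small chiral epoxide in two steps. The demands are attack at the allylic carbon with inversion and linear hydroformylation without alkene migration.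

10 to 1, 2 and 5 (through 8, 7 and 4): the acetal O–C3 bond, the auxiliary and the C5–C10 bond are cut. C5, which later steers the alkene face, is set by an auxiliary-controlled enolate alkylation. The demand is alkylation of a hindered enolate next to a quaternary carbon.

## Other disconnections considered

Alternative 1: The cut is the O–C3 bond of the ether bridge, traced back to cyclobutanone A2 in which C6 is still bonded to C3. In the forward step, Baeyer–Villiger oxidation of A2 lets the allylic bridgehead migrate with retention and gives lactone A1. In its favour, a terpene-derived cyclobutanone supplies C4 with its methyl groups and both bridgeheads in one absolute sense, and the ring expansion is strain-driven and regioselective for the more substituted, allylic carbon. Against it, A1 holds nine of the twenty carbons and none of the substituents of C10. C6 is at the lactone level and must be reduced to the ether, and the alkene must be turned regioselectively into the C1 ketone. The quaternary C10 then needs two C–C bond formations next to a bridgehead, and the cyclohexane and δ-lactone still have to be annulated with control of C9, C8 and C13. In comparison, this route settles the half of the structure that the chosen plan closes in one late step (step 17) and leaves the hard half open. Its key step is a ground-state reaction and more predictable than a photocycloaddition. On the absolute configuration of C3 and C5 it is the better plan, since that comes from the starting material and not from an auxiliary step. On step economy it is the weaker plan, because oxidation-state corrections and a separate spiro-annulation remain.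

Alternative 2: The cut is the C2–C3 bond. In the forward step the methyl ketone of A4 is silylated in the flask and its enol silane adds to the oxocarbenium ion from the methyl acetal, which gives methyl ester A3. In its favour, the three-atom bridge can only span the oxolane cis, so C3 is fixed without any control element, the conditions are mild, and the bicycle is made from a monocyclic oxolane at the end. Against it as the strategy-defining step, A4 already contains C10, C9, C8 and C13, so the central problem is only moved. The acrylate of A4 is exposed to amine, silyl triflate and a nucleophilic enol silane. The final hydrolysis of A3 must spare a lactone whose opening allows retro-aldol at C10. In comparison, the two plans are equal on this bond, because the chosen route uses the same closure as its step 17. Alternative 2 is better only in that nothing but ester cleavage follows the closure. The chosen route carries an alkyne through this step to avoid both the exposed acrylate and the hydrolysis, at the price of one more step afterwards, so step economy is equal.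

Alternative 3: The cuts are the C8–C9 and C13–C14 bonds. In the forward step, a thermal intramolecular Diels–Alder reaction of acrylate ester A6 closes the cyclohexene and the δ-lactone together and gives A5. In its favour, it forms two rings and two C–C bonds, equal to the chosen key step, and its three new stereocentres (C8, C9, C13) all persist, where the chosen key step keeps two of four; on this count it is better. The cis relation of C8 and C9 follows from the concerted suprafacial addition without a protonation step, which is also better, and no photochemical equipment is needed. Against it, ester tethers resist the reactive cisoid conformation, so high temperature or a Lewis acid would be needed on a β-alkoxy ketone. The quaternary C10 with both its CH2O and dienyl arms must be built beforehand on a hindered bicyclic ketone. The diene face relative to C10 decides C9 and is not obviously biased. C13 emerges cis to C10, so alkene hydrogenation, ketal removal and epimerisation must follow, after which two ketones compete in enol triflate formation. In comparison, the concerted mechanism is stereospecific where the chosen step passes through a biradical. The chosen plan builds C10 in the key step and not before it, and lets C5 and C13 steer the faces. Step economy is about equal once the steps after the cycloaddition are counted.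

Key step: step 14

Remark: the acetal carbon C3 is carried as a mixture of anomers from 9 to 34 (left undefined in the SMILES) and becomes a single bridgehead in step 17. The descriptor of the oxolane carbon C5 changes between R and S along the route only because CIP priorities change.

Remark: 1, 2, 5, 11, 12 and 25 are taken as commercial.

## Route

Step 1
Reactants: 1 3,3-dimethylpent-4-enoic acid; 2 (4R)-4-benzyl-1,3-oxazolidin-2-one
Product: 4 (4R)-4-benzyl-3-(3,3-dimethylpent-4-enoyl)-1,3-oxazolidin-2-one, via mixed pivalic anhydride 3 (not isolated)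
Conditions: t-BuCOCl, Et3N, THF, −20 °C; then LiCl, 2, −20 °C to rt
Reagents that add atoms: pivaloyl chloride, CC(C)(C)C(=O)Cl (acyl group of 3 only)
Why: N-acylation of the oxazolidinone through the mixed anhydride; the nucleophile attacks the carbonyl that is not flanked by the tert-butyl group.

Step 2
Reactants: 4; 5 tert-butyl bromoacetate
Product: 7 tert-butyl (3R)-3-{[(4R)-4-benzyl-2-oxo-1,3-oxazolidin-3-yl]carbonyl}-4,4-dimethylhex-5-enoate, via sodium Z-enolate 6 (not isolated)
Conditions: NaN(SiMe3)2, THF, −78 °C; then 5, −78 to −40 °C
Reagents that add atoms: sodium bis(trimethylsilyl)amide, C[Si](C)(C)[N-][Si](C)(C)C.[Na+] (sodium of 6 only)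
Why: Evans alkylation: the chelated Z-enolate is shielded on one face by the benzyl group and the reactive bromoacetate enters from the other, which sets C5 and forms the C5–C10 bond. The enolate is hindered by the adjacent quaternary carbon, so a highly reactive electrophile is chosen.

Step 3
Reactants: 7
Product: 8 tert-butyl (3R)-3-(hydroxymethyl)-4,4-dimethylhex-5-enoate
Conditions: LiBH4, H2O (1 equiv), Et2O, 0 °C
Reagents that add atoms: none
Why: Reductive cleavage of the auxiliary at the exocyclic imide carbonyl gives C6 as CH2OH. The tert-butyl ester is neither reduced nor lactonised under these conditions, and the auxiliary is recovered.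

Step 4
Reactants: 8
Product: 10 tert-butyl 2-[(3R)-5-methoxy-4,4-dimethyloxolan-3-yl]acetate, via lactol 9 (not isolated)
Conditions: O3, CH2Cl2/MeOH, −78 °C; Me2S, to rt; then camphorsulfonic acid (cat.), MeOH, rt
Reagents that add atoms: ozone, [O-][O+]=O (lactol oxygen of 9 only); methanol, CO
Why: Ozonolysis of the only alkene gives the C3 aldehyde, which the 1,4-related primary hydroxyl captures at once as the five-membered lactol. Acid-catalysed acetalisation in methanol then gives the methyl acetal while the tert-butyl ester stays intact.

Step 5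
Reactants: 11 (2S)-2-ethenyloxirane; 12 ethynyltri(propan-2-yl)silane
Product: 15 (2S)-2-ethenyl-4-[tri(propan-2-yl)silyl]but-3-yn-1-ol, via lithium silylacetylide 13 (not isolated), via diethyl(alkynyl)alumane 14 (not isolated)
Conditions: 12, n-BuLi, PhMe, 0 °C; Et2AlCl, 0 °C; then 11, −20 to 0 °C
Reagents that add atoms: n-butyllithium, [Li]CCCC (lithium of 13 only); diethylaluminium chloride, CC[Al](Cl)CC (aluminium unit of 14 only)
Why: Alkynylalane opening of a vinyl epoxide: the Lewis acidic aluminium activates the oxirane and the alkynyl group is delivered to the allylic carbon with inversion (SN2), which sets C13 and forms the C13–C16 bond.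

Step 6
Reactants: 15
Product: 16 (5S)-5-{[tri(propan-2-yl)silyl]ethynyl}oxan-2-ol (lactol of (4S)-4-(hydroxymethyl)-6-[tri(propan-2-yl)silyl]hex-5-ynal)
Conditions: Rh(acac)(CO)2 (cat.), Xantphos (cat.), CO/H2 (1:1, 10 bar), PhMe, 60 °C
Reagents that add atoms: carbon monoxide, [C-]#[O+]
Why: Linear-selective hydroformylation with a wide-bite-angle diphosphine adds C9 as the aldehyde at the terminal alkene carbon, and the primary hydroxyl captures it as the six-membered lactol. The hindered internal silyl alkyne should not react.

Step 7
Reactants: 10; 16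
Product: 19 tert-butyl (6S)-3-hydroxy-6-(hydroxymethyl)-2-[(3R)-5-methoxy-4,4-dimethyloxolan-3-yl]-8-[tri(propan-2-yl)silyl]oct-7-ynoate (mixture at C2 and C3 of the chain), via lithium enolate 17 (not isolated), via lithium alkoxide aldehyde 18 (not isolated)
Conditions: 10, LiN(i-Pr)2, THF, −78 °C; 16, LiN(SiMe3)2, THF, −78 to −40 °C; combine, −78 °C; aq. NH4Cl
Reagents that add atoms: lithium diisopropylamide, CC(C)[N-]C(C)C.[Li+] (lithium of 17 only); lithium bis(trimethylsilyl)amide, C[Si](C)(C)[N-][Si](C)(C)C.[Li+] (lithium of 18 only)
Why: Aldol addition of the ester enolate to the aldehyde that deprotonation releases from the lactol forms the C9–C10 bond. Both new carbinol and α-centres are removed in step 8, so the diastereomer mixture is carried on.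

Step 8
Reactants: 19
Product: 21 tert-butyl (2E,6S)-6-[(methanesulfonyloxy)methyl]-2-[(3S)-5-methoxy-4,4-dimethyloxolan-3-yl]-8-[tri(propan-2-yl)silyl]oct-2-en-7-ynoate, via bis-mesylate 20 (not isolated)
Conditions: MeSO2Cl, Et3N, CH2Cl2, 0 °C; then DBU, 0 °C to rt
Reagents that add atoms: methanesulfonyl chloride, CS(=O)(=O)Cl
Why: Both hydroxyls are mesylated and DBU then eliminates only the β-sulfonyloxy ester by an E1cB path. In the enolate-like transition state the chain avoids the ester group, which places C11 trans to the carbonyl and cis to C5 (E). The primary mesylate stays as the later leaving group.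

Step 9
Reactants: 21
Product: 22 (2S,5E)-7-hydroxy-6-[(3R)-5-methoxy-4,4-dimethyloxolan-3-yl]-2-{[tri(propan-2-yl)silyl]ethynyl}hept-5-en-1-yl methanesulfonate
Conditions: i-Bu2AlH, CH2Cl2, −78 to −40 °C; aq. potassium sodium tartrate
Reagents that add atoms: none
Why: 1,2-Reduction of the conjugated tert-butyl ester gives the allylic alcohol (C20) with the alkene geometry unchanged. The sulfonate and the silyl alkyne should survive at low temperature.

Step 10
Reactants: 22
Product: 23 (2S,5E)-7-{[tert-butyl(dimethyl)silyl]oxy}-6-[(3R)-5-methoxy-4,4-dimethyloxolan-3-yl]-2-{[tri(propan-2-yl)silyl]ethynyl}hept-5-en-1-yl methanesulfonate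
Conditions: t-BuMe2SiCl, imidazole, CH2Cl2, 0 °C
Reagents that add atoms: tert-butyldimethylsilyl chloride, CC(C)(C)[Si](C)(C)Cl
Why: Silylation of the primary allylic alcohol. It is done without delay, because traces of acid would let the free hydroxyl displace the methoxy group of the acetal.

Step 11
Reactants: 23
Product: 24 tert-butyl{[(2E,6S)-7-iodo-2-[(3R)-5-methoxy-4,4-dimethyloxolan-3-yl]-6-{[tri(propan-2-yl)silyl]ethynyl}hept-2-en-1-yl]oxy}dimethylsilane
Conditions: NaI, NaHCO3, acetone, 55 °C
Reagents that add atoms: sodium iodide, [Na+].[I-]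
Why: Finkelstein displacement of the primary mesylate. The buffered, neutral conditions leave the acetal and the silyl ether alone.

Step 12
Reactants: 25 2,2,6-trimethyl-4H-1,3-dioxin-4-one
Product: 26 5-iodo-2,2,6-trimethyl-4H-1,3-dioxin-4-one
Conditions: N-iodosuccinimide, AcOH, rt, dark
Reagents that add atoms: N-iodosuccinimide, O=C1CCC(=O)N1I
Why: Electrophilic iodination at the nucleophilic α-carbon of the vinylogous ester gives the sp2 coupling partner that already contains C1, C2, C7 and C8.

Step 13
Reactants: 24; 26
Product: 29 5-[(2R,5E)-7-{[tert-butyl(dimethyl)silyl]oxy}-6-[(3R)-5-methoxy-4,4-dimethyloxolan-3-yl]-2-{[tri(propan-2-yl)silyl]ethynyl}hept-5-en-1-yl]-2,2,6-trimethyl-4H-1,3-dioxin-4-one, via alkyllithium 27 (not isolated), via lithium borinate 28 (not isolated)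
Conditions: t-BuLi, Et2O, −78 °C; 9-MeO-9-BBN, THF, −78 °C to rt; then 26, PdCl2(dppf) (cat.), AsPh3, Cs2CO3, DMF/H2O, rt
Reagents that add atoms: tert-butyllithium, [Li]C(C)(C)C (lithium of 27 only); 9-methoxy-9-borabicyclo[3.3.1]nonane, COB1C2CCCC1CCC2 (boron unit of 28 only)
Why: Iodine–lithium exchange at −78 °C is faster than carbolithiation or deprotonation, and trapping as the borinate allows a B-alkyl Suzuki–Miyaura coupling with the α-iodo vinylogous ester at room temperature. The intact dioxinone is thus introduced under conditions that spare the acetal and the silyl ether.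

Step 14
Reactants: 29
Product: 30 photoadduct (1S,5R,8R,9S,10S,13R): a 2,2-dimethyl-1,3-dioxan-4-one cis-fused across C1–C8 to a cyclobutane (C1, C8, C9, C10) that is cis-fused across C8–C9 to the new cyclohexane; C1 carries the C2 methyl, C10 carries CH2OSiMe2t-Bu and the (3R)-5-methoxy-4,4-dimethyloxolan-3-yl group, C13 carries the silylethynyl group
Conditions: hν (300 nm, Pyrex), MeCN, 0 °C, 0.003 M, Ar
Reagents that add atoms: none
Why: Direct excitation of the dioxinone and intersystem crossing give its triplet enone, whose α-carbon C8 bonds to the alkene CH (C9) to form a 1,4-biradical with tertiary radical centres at C1 (oxygen-stabilised) and C10; spin inversion and collapse then form C1–C10. The closest known reaction type is the intramolecular enone–alkene [2+2] photocycloaddition of 2,2-dimethyl-1,3-dioxin-4-ones, the first half of a de Mayo sequence. The cyclohexane closes in a 6-exo-trig sense (1,6-closure; with four tether atoms no 1,5-closure exists, so the fused and not the crossed adduct is expected), and the cyclobutane closes by recombination of the 1,4-biradical. C8 and C1 are fixed by the obligatory cis fusion of the four-membered ring to both six-membered rings and are erased in step 15. C9 is set in the first bond formation: the tether folds as a chair with the C13 alkynyl group equatorial, and allylic strain holds C5–H in the alkene plane next to C11 so that the CMe2 arm of the oxolane blocks one face; both elements call for the same face (anti to CMe2), which is the one required. C10 follows from conservation of the E geometry when collapse is faster than rotation about C9–C10, and the same face of C10 is again the one remote from CMe2. Irradiation without a triplet sensitiser avoids E/Z isomerisation of the alkene, high dilution suppresses dimerisation, and the bulky silyl alkyne, the silyl ether and the acetal do not absorb at 300 nm.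

Step 15
Reactants: 30
Product: 32 methyl (1S,2R,5R)-2-{(2S)-1-{[tert-butyl(dimethyl)silyl]oxy}-2-[(3S)-5-methoxy-4,4-dimethyloxolan-3-yl]-3-oxobutan-2-yl}-5-{[tri(propan-2-yl)silyl]ethynyl}cyclohexane-1-carboxylate, via cyclobutanol ester 31 (not isolated)
Conditions: K2CO3 (cat.), MeOH, 0 °C to rt
Reagents that add atoms: methanol, CO
Why: Methoxide opens the dioxanone at its carbonyl, acetone is lost, and the strained cyclobutanolate undergoes retro-aldol cleavage of C1–C8, which completes the de Mayo sequence. The ester enolate is protonated by methanol anti to the bulky C10 substituent, which sits pseudo-axial to avoid allylic strain, so the cis ester is expected.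

Step 16
Reactants: 32
Product: 34 (4S,4aR,7R,8aS)-4-acetyl-7-ethynyl-4-[(3S)-5-methoxy-4,4-dimethyloxolan-3-yl]-3,4,4a,5,6,7,8,8a-octahydro-1H-isochromen-1-one, via hydroxy ester 33 (not isolated)
Conditions: Bu4NF, THF, 0 °C to rt; aq. NH4Cl
Reagents that add atoms: none
Why: Fluoride removes the O-silyl and C-silyl groups, and the alkoxide closes the δ-lactone on the cis ester (6-exo-trig); this should outrun retro-aldol loss of formaldehyde from the β-alkoxide ketone. The cis-fused lactone places the small CH2O arm in the crowded sector at C10 and should also be the isomer favoured if C8 equilibrates.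

Step 17
Reactants: 34
Product: 36 (1S,2S,4a′R,5S,7′R,8a′S)-7′-ethynyl-8,8-dimethyloctahydro-1′H-spiro[6-oxabicyclo[3.2.1]octane-2,4′-isochromene]-1′,3-dione, via silyl enol ether 35 (not isolated)
Conditions: Me3SiOTf, i-Pr2NEt, CH2Cl2, −78 to −20 °C
Reagents that add atoms: trimethylsilyl trifluoromethanesulfonate, C[Si](C)(C)OS(=O)(=O)C(F)(F)F (silyl group of 35 only)
Why: The silyl triflate and amine convert the methyl ketone (enolisable only toward C2, since C10 is quaternary) into its enol silane, and the triflate ionises the methyl acetal to the cyclic oxocarbenium ion. Intramolecular Mukaiyama-type addition forms C2–C3, and the three-atom bridge can only span the oxolane cis, which fixes C3.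

Step 18
Reactants: 36
Product: 37 2-[(1S,2S,4a′R,5S,7′R,8a′S)-8,8-dimethyl-1′,3-dioxooctahydro-1′H-spiro[6-oxabicyclo[3.2.1]octane-2,4′-isochromen]-7′-yl]prop-2-enoic acid (CNP0268721.1)
Conditions: Pd(OAc)2 (cat.), 2-(diphenylphosphino)pyridine (cat.), TsOH·H2O (cat.), CO (10 bar), H2O, acetone, 50 °C
Reagents that add atoms: carbon monoxide, [C-]#[O+]; water, O
Why: Palladium-catalysed Markovnikov hydroxycarbonylation of the terminal alkyne: the palladium hydride adds with the metal on the internal carbon, CO inserts and water releases the 2-substituted acrylic acid directly. The mildly acidic aqueous medium should spare the lactone, the ketone and C8.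

## Compound list

1 | 3,3-dimethylpent-4-enoic acid | C=CC(C)(C)CC(=O)O | starting material
2 | (4R)-4-benzyl-1,3-oxazolidin-2-one | O=C1N[C@H](Cc2ccccc2)CO1 | starting material
3 | 3,3-dimethylpent-4-enoic pivalic anhydride | C=CC(C)(C)CC(=O)OC(=O)C(C)(C)C | intermediate (not isolated)
4 | (4R)-4-benzyl-3-(3,3-dimethylpent-4-enoyl)-1,3-oxazolidin-2-one | C=CC(C)(C)CC(=O)N1[C@H](Cc2ccccc2)COC1=O | intermediate
5 | tert-butyl bromoacetate | CC(C)(C)OC(=O)CBr | starting material
6 | sodium (Z)-enolate of 4 | C=CC(C)(C)/C=C(\[O-])N1[C@H](Cc2ccccc2)COC1=O.[Na+] | intermediate (not isolated)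
7 | tert-butyl (3R)-3-{[(4R)-4-benzyl-2-oxo-1,3-oxazolidin-3-yl]carbonyl}-4,4-dimethylhex-5-enoate | CC(C)(C)OC(=O)C[C@H](C(C)(C)C=C)C(=O)N1[C@H](Cc2ccccc2)COC1=O | intermediate
8 | tert-butyl (3R)-3-(hydroxymethyl)-4,4-dimethylhex-5-enoate | CC(C)(C)OC(=O)C[C@H](C(C)(C)C=C)CO | intermediate
9 | tert-butyl 2-[(3R)-5-hydroxy-4,4-dimethyloxolan-3-yl]acetate (lactol, both anomers) | CC(C)(C)OC(=O)C[C@H]1COC(O)C1(C)C | intermediate (not isolated)
10 | tert-butyl 2-[(3R)-5-methoxy-4,4-dimethyloxolan-3-yl]acetate (both anomers) | CC(C)(C)OC(=O)C[C@H]1COC(OC)C1(C)C | intermediate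
11 | (2S)-2-ethenyloxirane | C=C[C@H]1CO1 | starting material
12 | ethynyltri(propan-2-yl)silane | C#C[Si](C(C)C)(C(C)C)C(C)C | starting material
13 | lithium [tri(propan-2-yl)silyl]acetylide | [Li]C#C[Si](C(C)C)(C(C)C)C(C)C | intermediate (not isolated)
14 | diethyl{[tri(propan-2-yl)silyl]ethynyl}alumane | CC[Al](CC)C#C[Si](C(C)C)(C(C)C)C(C)C | intermediate (not isolated)
15 | (2S)-2-ethenyl-4-[tri(propan-2-yl)silyl]but-3-yn-1-ol | OC[C@H](C#C[Si](C(C)C)(C(C)C)C(C)C)C=C | intermediate
16 | (5S)-5-{[tri(propan-2-yl)silyl]ethynyl}oxan-2-ol (both anomers) | OC1CC[C@@H](C#C[Si](C(C)C)(C(C)C)C(C)C)CO1 | intermediate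
17 | lithium enolate of 10 | [Li+].CC(C)(C)OC([O-])=C[C@H]1COC(OC)C1(C)C | intermediate (not isolated)
18 | lithium (2S)-5-oxo-2-{[tri(propan-2-yl)silyl]ethynyl}pentan-1-olate | [Li+].[O-]C[C@H](C#C[Si](C(C)C)(C(C)C)C(C)C)CCC=O | intermediate (not isolated)
19 | tert-butyl (6S)-3-hydroxy-6-(hydroxymethyl)-2-[(3R)-5-methoxy-4,4-dimethyloxolan-3-yl]-8-[tri(propan-2-yl)silyl]oct-7-ynoate | CC(C)(C)OC(=O)C(C(O)CC[C@@H](C#C[Si](C(C)C)(C(C)C)C(C)C)CO)[C@H]1COC(OC)C1(C)C | intermediate
20 | bis(methanesulfonate) of 19 | CC(C)(C)OC(=O)C(C(OS(C)(=O)=O)CC[C@@H](C#C[Si](C(C)C)(C(C)C)C(C)C)COS(C)(=O)=O)[C@H]1COC(OC)C1(C)C | intermediate (not isolated)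
21 | tert-butyl (2E,6S)-6-[(methanesulfonyloxy)methyl]-2-[(3S)-5-methoxy-4,4-dimethyloxolan-3-yl]-8-[tri(propan-2-yl)silyl]oct-2-en-7-ynoate | CS(=O)(=O)OC[C@H](C#C[Si](C(C)C)(C(C)C)C(C)C)CC/C=C(C(=O)OC(C)(C)C)\[C@H]1COC(OC)C1(C)C | intermediate
22 | (2S,5E)-7-hydroxy-6-[(3R)-5-methoxy-4,4-dimethyloxolan-3-yl]-2-{[tri(propan-2-yl)silyl]ethynyl}hept-5-en-1-yl methanesulfonate | CS(=O)(=O)OC[C@H](C#C[Si](C(C)C)(C(C)C)C(C)C)CC/C=C(CO)\[C@H]1COC(OC)C1(C)C | intermediate
23 | (2S,5E)-7-{[tert-butyl(dimethyl)silyl]oxy}-6-[(3R)-5-methoxy-4,4-dimethyloxolan-3-yl]-2-{[tri(propan-2-yl)silyl]ethynyl}hept-5-en-1-yl methanesulfonate | CS(=O)(=O)OC[C@H](C#C[Si](C(C)C)(C(C)C)C(C)C)CC/C=C(CO[Si](C)(C)C(C)(C)C)\[C@H]1COC(OC)C1(C)C | intermediate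
24 | tert-butyl{[(2E,6S)-7-iodo-2-[(3R)-5-methoxy-4,4-dimethyloxolan-3-yl]-6-{[tri(propan-2-yl)silyl]ethynyl}hept-2-en-1-yl]oxy}dimethylsilane | IC[C@H](C#C[Si](C(C)C)(C(C)C)C(C)C)CC/C=C(CO[Si](C)(C)C(C)(C)C)\[C@H]1COC(OC)C1(C)C | intermediate
25 | 2,2,6-trimethyl-4H-1,3-dioxin-4-one | CC1=CC(=O)OC(C)(C)O1 | starting material
26 | 5-iodo-2,2,6-trimethyl-4H-1,3-dioxin-4-one | CC1=C(I)C(=O)OC(C)(C)O1 | intermediate
27 | primary alkyllithium from 24 | [Li]C[C@H](C#C[Si](C(C)C)(C(C)C)C(C)C)CC/C=C(CO[Si](C)(C)C(C)(C)C)\[C@H]1COC(OC)C1(C)C | intermediate (not isolated)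
28 | lithium B-alkyl-B-methoxy-9-borabicyclo[3.3.1]nonanate from 27 | [Li+].CO[B-]1(C[C@H](C#C[Si](C(C)C)(C(C)C)C(C)C)CC/C=C(CO[Si](C)(C)C(C)(C)C)\[C@H]2COC(OC)C2(C)C)C3CCCC1CCC3 | intermediate (not isolated)
29 | 5-[(2R,5E)-7-{[tert-butyl(dimethyl)silyl]oxy}-6-[(3R)-5-methoxy-4,4-dimethyloxolan-3-yl]-2-{[tri(propan-2-yl)silyl]ethynyl}hept-5-en-1-yl]-2,2,6-trimethyl-4H-1,3-dioxin-4-one | CC1=C(C[C@H](C#C[Si](C(C)C)(C(C)C)C(C)C)CC/C=C(CO[Si](C)(C)C(C)(C)C)\[C@H]2COC(OC)C2(C)C)C(=O)OC(C)(C)O1 | intermediate
30 | cyclobutane photoadduct (1S,5R,8R,9S,10S,13R), dioxanone/cyclobutane/cyclohexane all cis-fused | C[C@@]12OC(C)(C)OC(=O)[C@@]13C[C@H](C#C[Si](C(C)C)(C(C)C)C(C)C)CC[C@H]3[C@@]2(CO[Si](C)(C)C(C)(C)C)[C@H]4COC(OC)C4(C)C | intermediate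
31 | cyclobutanol methyl ester from methanolysis of 30 (configurations as in 30) | C[C@@]1(O)[C@@]2(C(=O)OC)C[C@H](C#C[Si](C(C)C)(C(C)C)C(C)C)CC[C@H]2[C@@]1(CO[Si](C)(C)C(C)(C)C)[C@H]3COC(OC)C3(C)C | intermediate (not isolated)
32 | methyl (1S,2R,5R)-2-{(2S)-1-{[tert-butyl(dimethyl)silyl]oxy}-2-[(3S)-5-methoxy-4,4-dimethyloxolan-3-yl]-3-oxobutan-2-yl}-5-{[tri(propan-2-yl)silyl]ethynyl}cyclohexane-1-carboxylate | COC(=O)[C@H]1C[C@H](C#C[Si](C(C)C)(C(C)C)C(C)C)CC[C@H]1[C@](CO[Si](C)(C)C(C)(C)C)(C(C)=O)[C@H]2COC(OC)C2(C)C | intermediate
33 | methyl (1S,2R,5R)-5-ethynyl-2-{(2S)-1-hydroxy-2-[(3S)-5-methoxy-4,4-dimethyloxolan-3-yl]-3-oxobutan-2-yl}cyclohexane-1-carboxylate | COC(=O)[C@H]1C[C@H](C#C)CC[C@H]1[C@](CO)(C(C)=O)[C@H]2COC(OC)C2(C)C | intermediate (not isolated)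
34 | (4S,4aR,7R,8aS)-4-acetyl-7-ethynyl-4-[(3S)-5-methoxy-4,4-dimethyloxolan-3-yl]-3,4,4a,5,6,7,8,8a-octahydro-1H-isochromen-1-one | C#C[C@@H]1CC[C@@H]2[C@H](C1)C(=O)OC[C@@]2(C(C)=O)[C@H]1COC(OC)C1(C)C | intermediate
35 | trimethylsilyl enol ether of the acetyl group of 34 | C#C[C@@H]1CC[C@@H]2[C@H](C1)C(=O)OC[C@@]2(C(=C)O[Si](C)(C)C)[C@H]1COC(OC)C1(C)C | intermediate (not isolated)
36 | (1S,2S,4a′R,5S,7′R,8a′S)-7′-ethynyl-8,8-dimethyloctahydro-1′H-spiro[6-oxabicyclo[3.2.1]octane-2,4′-isochromene]-1′,3-dione | C#C[C@@H]1CC[C@@H]2[C@H](C1)C(=O)OC[C@]21C(=O)C[C@@H]2OC[C@H]1C2(C)C | intermediate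
37 | 2-[(1S,2S,4a′R,5S,7′R,8a′S)-8,8-dimethyl-1′,3-dioxooctahydro-1′H-spiro[6-oxabicyclo[3.2.1]octane-2,4′-isochromen]-7′-yl]prop-2-enoic acid | C=C(C(=O)O)[C@@H]1CC[C@@H]2[C@H](C1)C(=O)OC[C@]21C(=O)C[C@@H]2OC[C@H]1C2(C)C | target

## Step count and least certain steps

Total: 18 steps. Longest linear sequence: 15 steps (steps 1–4, 7–11, 13–18, from 1).

Step 14 (key step). The most likely failure is loss of stereochemical information in the triplet biradical: rotation about C9–C10 before collapse would scramble C10, and the face of the first bond formation could be less well differentiated than the chair and allylic-strain arguments suggest; slow 1,6-closure could also lead to reversion and isomerisation of the alkene. The fallback turns C10 into a ring atom of a rigid bicycle, so that the gem-dimethyl bridge blocks one face of both alkene carbons whatever the biradical does. From 22, a trace of pyridinium tosylate in benzene should expel methanol and give the bicyclic acetal mesylate F1 (C20–O bonded to C3). NaI then gives the bicyclic acetal iodide F2, and coupling with 26 as in step 13 gives the bicyclic acetal dioxinone F3. Irradiation as in step 14 gives the bicyclic acetal photoadduct F4, and K2CO3 in MeOH gives the bicyclic acetal keto ester F5. Camphorsulfonic acid in MeOH opens the bicyclic acetal reversibly; only the form with a free C20 hydroxyl can lactonise, which should funnel the material to the silylalkynyl lactone F6. Bu4NF then removes the alkynyl silyl group and the route is rejoined at 34.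

Step 5. The alkynylalane may attack the terminal epoxide carbon or add in a conjugate (SN2′) sense, and partial ionisation at the allylic carbon would erode the configuration of C13. The fallback builds the same centre by catalyst-controlled SN2′ substitution. Commercial (Z)-but-2-ene-1,4-diol is converted into the mono(4-methoxybenzyl) ether F7 (NaH, 4-methoxybenzyl chloride) and then into the allylic diethyl phosphate F8 (ClP(O)(OEt)2, pyridine). Copper-catalysed enantioselective allylic substitution with 12 (CuCl, chiral N-heterocyclic carbene ligand, LiOt-Bu) gives the 4-methoxybenzyl ether of 15 F9, and oxidative removal of the benzyl ether with DDQ returns to the route at 15.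

Step 8. The E1cB elimination may give an E/Z mixture, because the α-substituent is branched and the usual preference for the chain trans to the ester is weakened. The fallback fixes the geometry before the C–C bond is made and then couples with retention. From 10, formylation (LiN(i-Pr)2, HCO2Et) gives the α-formyl ester F10. Triflation under non-chelating conditions (Tf2O, i-Pr2NEt) gives the (E)-enol triflate F11, whose isomers can be separated. From 15, MeSO2Cl/Et3N gives the mesylate F12, and hydroboration with 9-BBN gives the B-alkyl-9-BBN F13. B-alkyl Suzuki–Miyaura coupling of F13 with F11 (PdCl2(dppf), K3PO4) returns to the route at 21.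

Step 13. The primary alkyllithium may cyclise onto the C9=C10 alkene or be quenched at the propargylic position; transmetalation to palladium may be slow enough for β-hydride elimination to compete, and the dioxinone may be opened by aqueous base. The fallback uses enolate alkylation and a thermal dioxinone synthesis. From 24, the sodium enolate of tert-butyl acetoacetate (NaH, THF/DMF) gives the C-alkylated tert-butyl β-keto ester F14. Heating F14 with acetone in toluene in a sealed tube releases tert-butanol and the acylketene, which acetone traps as the dioxinone; this returns to the route at 29 without acid.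

Step 18. Hydropalladation may proceed in the anti-Markovnikov sense and give the linear acid, or palladium hydride may move the new double bond into the ring position at C13; the acid co-catalyst may also epimerise C8. The fallback separates the regiochemical step from the carbonylation. From 36, Markovnikov hydroiodination (Me3SiCl, NaI, H2O, MeCN) gives the 2-iodoalkene F15, and hydroxycarbonylation of this vinyl iodide (Pd(OAc)2, PPh3, CO, KOAc, DMF/H2O) returns to the route at 37.

## Further compounds

F1 | step 14 | (2S,5E)-5-(8,8-dimethyl-2,7-dioxabicyclo[3.2.1]octan-4-ylidene)-2-{[tri(propan-2-yl)silyl]ethynyl}pentyl methanesulfonate (bicyclic acetal from 22) | CS(=O)(=O)OC[C@H](C#C[Si](C(C)C)(C(C)C)C(C)C)CC/C=C1/CO[C@@H]2OC[C@H]1C2(C)C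
F2 | step 14 | iodide corresponding to F1 | IC[C@H](C#C[Si](C(C)C)(C(C)C)C(C)C)CC/C=C1/CO[C@@H]2OC[C@H]1C2(C)C
F3 | step 14 | 5-substituted 2,2,6-trimethyl-4H-1,3-dioxin-4-one carrying the bicyclic acetal | CC1=C(C[C@H](C#C[Si](C(C)C)(C(C)C)C(C)C)CC/C=C2/CO[C@@H]3OC[C@H]2C3(C)C)C(=O)OC(C)(C)O1
F4 | step 14 | cyclobutane photoadduct with C10 spiro to the bicyclic acetal | C[C@@]12OC(C)(C)OC(=O)[C@@]13C[C@H](C#C[Si](C(C)C)(C(C)C)C(C)C)CC[C@H]3[C@]24CO[C@@H]5OC[C@H]4C5(C)C
F5 | step 14 | keto methyl ester with the bicyclic acetal | COC(=O)[C@H]1C[C@H](C#C[Si](C(C)C)(C(C)C)C(C)C)CC[C@H]1[C@@]2(C(C)=O)CO[C@@H]3OC[C@H]2C3(C)C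
F6 | step 14 | C-silylated form of 34 (triisopropylsilyl on the alkyne) | CC(C)[Si](C#C[C@@H]1CC[C@@H]2[C@H](C1)C(=O)OC[C@@]2(C(C)=O)[C@H]1COC(OC)C1(C)C)(C(C)C)C(C)C
F7 | step 5 | (2Z)-4-[(4-methoxyphenyl)methoxy]but-2-en-1-ol | COc1ccc(COC/C=C\CO)cc1
F8 | step 5 | diethyl (2Z)-4-[(4-methoxyphenyl)methoxy]but-2-en-1-yl phosphate | CCOP(=O)(OCC)OC/C=C\COCc1ccc(OC)cc1
F9 | step 5 | 4-methoxybenzyl ether of 15 | COc1ccc(COC[C@H](C#C[Si](C(C)C)(C(C)C)C(C)C)C=C)cc1
F10 | step 8 | tert-butyl 2-[(3R)-5-methoxy-4,4-dimethyloxolan-3-yl]-3-oxopropanoate | CC(C)(C)OC(=O)C(C=O)[C@H]1COC(OC)C1(C)C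
F11 | step 8 | tert-butyl (2E)-2-[(3S)-5-methoxy-4,4-dimethyloxolan-3-yl]-3-[(trifluoromethanesulfonyl)oxy]prop-2-enoate | FC(F)(F)S(=O)(=O)O/C=C(C(=O)OC(C)(C)C)\[C@H]1COC(OC)C1(C)C
F12 | step 8 | (2S)-2-ethenyl-4-[tri(propan-2-yl)silyl]but-3-yn-1-yl methanesulfonate | CS(=O)(=O)OC[C@H](C#C[Si](C(C)C)(C(C)C)C(C)C)C=C
F13 | step 8 | B-alkyl-9-borabicyclo[3.3.1]nonane from F12 | CS(=O)(=O)OC[C@H](C#C[Si](C(C)C)(C(C)C)C(C)C)CCB1C2CCCC1CCC2
F14 | step 13 | tert-butyl 2-acetyl-substituted ester from 24 (tert-butyl 3-oxobutanoate alkylated at C2) | CC(=O)C(C[C@H](C#C[Si](C(C)C)(C(C)C)C(C)C)CC/C=C(CO[Si](C)(C)C(C)(C)C)\[C@H]1COC(OC)C1(C)C)C(=O)OC(C)(C)C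
F15 | step 18 | 2-iodoalkene from 36 (1-iodoethenyl at C13) | C=C(I)[C@@H]1CC[C@@H]2[C@H](C1)C(=O)OC[C@]21C(=O)C[C@@H]2OC[C@H]1C2(C)C
A1 | alternative 1 | 8,8-dimethyl-6-oxabicyclo[3.2.1]oct-3-en-7-one | O=C1O[C@H]2C=CC[C@@H]1C2(C)C
A2 | alternative 1 | 6,6-dimethylbicyclo[3.1.1]hept-2-en-7-one | O=C1[C@H]2C=CC[C@@H]1C2(C)C
A3 | alternative 2 | methyl ester of 37 | COC(=O)C(=C)[C@@H]1CC[C@@H]2[C@H](C1)C(=O)OC[C@]21C(=O)C[C@@H]2OC[C@H]1C2(C)C
A4 | alternative 2 | methyl 2-[(4S,4aR,7R,8aS)-4-acetyl-4-[(3S)-5-methoxy-4,4-dimethyloxolan-3-yl]-1-oxooctahydro-1H-isochromen-7-yl]prop-2-enoate | COC(=O)C(=C)[C@@H]1CC[C@@H]2[C@H](C1)C(=O)OC[C@@]2(C(C)=O)[C@H]1COC(OC)C1(C)C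
A5 | alternative 3 | cis-fused cyclohexene spirolactone with the dioxolane-bearing carbon cis to the spiro carbon | CC3(OCCO3)[C@H]1C=C[C@@H]2[C@H](C1)C(=O)OC[C@]21C(=O)C[C@@H]2OC[C@H]1C2(C)C
A6 | alternative 3 | acrylate ester of the bicyclic ketone carrying the (E,E)-dienyl group on the spiro carbon | C=CC(=O)OC[C@@]1(/C=C/C=C/C2(C)OCCO2)C(=O)C[C@@H]3OC[C@H]1C3(C)C
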